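**Retrosynthetic overview**

1. The (Z)-3-methylglutaconyl half-ester comes last, from ring-opening of 3-methylglutaconic anhydride by the C6–OH of a C5,C11-bis-silylated triol.
2. The C10–C11 unit comes from hydroxymethylation of a C1 methyl ketone, the C1 methyl from alkylation of a carboxylate dianion anti to the sec-butyl group, and the C8 methyl from OH-directed hydrogenation of an exocyclic methylene.
3. Ring A (C3=C4) is closed by ring-closing metathesis of a vinyl/propenyl diene; the C1–C2 bond and the C2 stereocentre come from an Ireland–Claisen rearrangement with 1,3-chirality transfer.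
4. The Claisen ester is made by alkylating a quinic-acid-derived cyclohexanone enolate (after vinyl cuprate addition) with the bromoacetate of (2R,3E,5R)-5-methylhept-3-en-2-ol, itself made from tiglic acid.
5. Ring order: ring B is carried intact from (−)-quinic acid; ring A is formed late by the metathesis.

Assumption: locants follow the decalin numbering of the target (C1 quaternary, C2 sec-butyl, C3=C4, C4a, C5–OH, C6–O-acyl, C7, C8–Me, C8a; C9–C11 = 3-hydroxypropanoyl chain), β is the face of H-4a, and simple reagents are identified by name and SMILES instead of a number.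

**Ring-B fragment (steps 1–5)**

Step 1
Reactants: 1 (−)-quinic acid
Product: 2 3,4-O-isopropylidene-1,5-quinide
Conditions: 2,2-dimethoxypropane, p-TsOH (cat.), acetone, reflux
Reagents that add atoms: 2,2-dimethoxypropane, COC(C)(C)OC
Why: Acid-catalysed acetalisation protects the only cis-diol while the carboxyl group, cis to the remaining secondary OH, closes the γ-lactone; no stereocentre is changed.

Step 2
Reactants: 2 3,4-O-isopropylidene-1,5-quinide
Product: 3 acetonide triol (lactone reduced to CH2OH and free secondary OH)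
Conditions: NaBH4, EtOH, 0 °C to rt
Reagents that add atoms: none
Why: Hydride reduction of the strained bicyclic lactone gives the tertiary/primary 1,2-diol needed for cleavage.

Step 3
Reactants: 3 acetonide triol
Product: 4 (3R,4S,5R)-3-hydroxy-4,5-(isopropylidenedioxy)cyclohexan-1-one
Conditions: NaIO4, pH 7 phosphate buffer, H2O, 0 °C to rt
Reagents that add atoms: none
Why: Malaprade glycol cleavage removes the CH2OH carbon as formaldehyde and leaves the ring ketone.

Step 4
Reactants: 4 (3R,4S,5R)-3-hydroxy-4,5-(isopropylidenedioxy)cyclohexan-1-one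
Product: 6 (4S,5R)-4,5-(isopropylidenedioxy)cyclohex-2-en-1-one, via mesylate 5 (not isolated)
Conditions: MsCl, Et3N, CH2Cl2, 0 °C
Reagents that add atoms: none
Why: Mesylation of the β-hydroxy ketone followed by E1cB elimination gives the enone; the two acetonide stereocentres (future C5 and C6) are untouched.

Step 5
Reactants: 6 (4S,5R)-4,5-(isopropylidenedioxy)cyclohex-2-en-1-one
Product: 7 TMS enol ether of the 3-vinyl ketone (vinyl trans to the neighbouring acetonide oxygen)
Conditions: CH2=CHMgBr, CuBr·SMe2 (10 mol%), TMSCl, HMPA, THF, −78 °C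
Reagents that add atoms: vinylmagnesium bromide, C=C[Mg]Br; chlorotrimethylsilane, C[Si](C)(C)Cl
Why: TMSCl-accelerated copper-catalysed conjugate addition delivers the vinyl group anti to the adjacent acetonide oxygen (sets C4a) and traps the regio-defined enolate.

**Allyl fragment (steps 6–10)**

Step 6
Reactants: 8 tiglic acid
Product: 9 (R)-2-methylbutanoic acid
Conditions: H2 (1.5 atm), Ru(OAc)2[(R)-H8-BINAP] (0.5 mol%), MeOH, 15 °C
Reagents that add atoms: none
Why: Noyori-type asymmetric hydrogenation of the α,β-unsaturated acid; the (R)-ligand is expected to set the (R) α-methyl centre, the later sec-butyl stereocentre.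

Step 7
Reactants: 9 (R)-2-methylbutanoic acid
Product: 10 (R)-2-methylbutan-1-ol
Conditions: LiAlH4, Et2O, 0 °C to reflux
Reagents that add atoms: none
Why: Hydride reduction of the acid; the stereocentre is not epimerised.

Step 8
Reactants: 10 (R)-2-methylbutan-1-ol
Product: 12 (3E,5R)-5-methylhept-3-en-2-one, via (R)-2-methylbutanal 11 (not isolated)
Conditions: TEMPO (10 mol%), PhI(OAc)2, CH2Cl2, rt; then Ph3P=CHC(O)CH3, rt to 40 °C
Reagents that add atoms: 1-(triphenylphosphoranylidene)propan-2-one, CC(=O)C=P(c1ccccc1)(c1ccccc1)c1ccccc1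
Why: Non-basic TEMPO oxidation and in-situ Wittig olefination with a stabilised ylide give the (E)-enone without isolating or epimerising the volatile α-chiral aldehyde.

Step 9
Reactants: 12 (3E,5R)-5-methylhept-3-en-2-one
Product: 13 (2R,3E,5R)-5-methylhept-3-en-2-ol
Conditions: (S)-2-methyl-CBS-oxazaborolidine (20 mol%), catecholborane, toluene, −78 °C
Reagents that add atoms: none
Why: Corey–Bakshi–Shibata reduction; with the (S)-catalyst the alkenyl (large) / methyl (small) ketone gives the (R)-carbinol under reagent control.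

Step 10
Reactants: 13 (2R,3E,5R)-5-methylhept-3-en-2-ol
Product: 14 (2R,3E,5R)-5-methylhept-3-en-2-yl bromoacetate
Conditions: BrCH2COBr, pyridine, CH2Cl2, −20 to 0 °C
Reagents that add atoms: bromoacetyl bromide, BrCC(Br)=O
Why: Simple O-acylation with the acid bromide; no stereocentre is involved.

**Acyl fragment (steps 11–13)**

Step 11
Reactants: 15 ethyl acetoacetate (2 equiv)
Product: 16 ethyl isodehydroacetate
Conditions: conc. H2SO4, rt, 5 d; ice quench
Reagents that add atoms: none
Why: Acid-mediated self-condensation of the β-keto ester (C-acylation then enol-lactonisation) gives the 2-pyranone.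

Step 12
Reactants: 16 ethyl isodehydroacetate
Product: 17 3-methylglutaconic acid (Z shown; E/Z mixture converges in step 13)
Conditions: aq. NaOH, reflux; then HCl to pH 1
Reagents that add atoms: water (delivered as NaOH), O
Why: Hydroxide opens the pyranone, retro-Claisen cleavage expels acetate and the ester is saponified.

Step 13
Reactants: 17 3-methylglutaconic acid
Product: 18 3-methylglutaconic anhydride (4-methyl-2H-pyran-2,6(3H)-dione)
Conditions: Ac2O, 100 °C, 15 min; crystallise
Reagents that add atoms: none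
Why: Dehydration to the six-membered cyclic anhydride, which can only form with the two carboxyls cis, fixes the Z geometry needed in the target.

**Union and endgame (steps 14–23)**

Step 14
Reactants: 7 TMS enol ether; 14 (2R,3E,5R)-5-methylhept-3-en-2-yl bromoacetate
Product: 20 (2R,3E,5R)-5-methylhept-3-en-2-yl 2-[4,5-(isopropylidenedioxy)-2-oxo-6-vinylcyclohexyl]acetate, via lithium enolate 19 (not isolated)
Conditions: MeLi (1.0 equiv), THF, 0 °C; then 14, HMPA, −78 to −30 °C; AcOH quench
Reagents that add atoms: none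
Why: MeLi frees the regio-defined lithium enolate, and SN2 enolate alkylation by the α-bromo ester occurs trans to the neighbouring vinyl group, setting C8a and joining the two main fragments.

Step 15
Reactants: 20 keto ester
Product: 21 (2R,3E,5R)-5-methylhept-3-en-2-yl 2-[4,5-(isopropylidenedioxy)-2-methylidene-6-vinylcyclohexyl]acetate
Conditions: Zn, CH2Br2, TiCl4, THF–CH2Cl2, 0 °C to rt
Reagents that add atoms: dibromomethane, BrCBr
Why: Lombardo–Takai methylenation is non-basic, so the ketone is converted to the exocyclic alkene without touching the ester or causing β-elimination of the acetonide oxygen.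

Step 16
Reactants: 21 methylidene allylic ester
Product: 24 diene acid (3S,4E)-3-[(2R)-butan-2-yl]-2-[4,5-(isopropylidenedioxy)-2-methylidene-6-vinylcyclohexyl]hex-4-enoic acid (C1 epimers; major drawn), via silyl ketene acetal 22 (not isolated), via trimethylsilyl ester 23 (not isolated)
Conditions: LDA, TMSCl–Et3N, THF, −78 °C to 60 °C; then 1 M aq. HCl
Reagents that add atoms: none
Why: Ireland–Claisen rearrangement; the shift is suprafacial with the carbinol methyl pseudo-equatorial, so the (R)-carbinol is transferred to C2 (S) with an (E)-propenyl group whatever the enolate geometry, and the C1 epimer ratio is irrelevant because C1 is re-enolised in step 18.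

Step 17
Reactants: 24 diene acid
Product: 25 trans-fused octalin acid (ring A closed; C3=C4; C8 exocyclic methylene; acetonide)
Conditions: second-generation Grubbs catalyst (5 mol%), CH2Cl2, 40 °C
Reagents that add atoms: none
Why: Ring-closing metathesis between the C4a vinyl and C2 propenyl groups closes six-membered ring A with loss of propene; the hindered 1,1-disubstituted exocyclic alkene should not compete.

Step 18
Reactants: 25 octalin acid
Product: 27 C1-methylated acid (C1 methyl β; carboxyl α), via dilithium enediolate 26 (not isolated)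
Conditions: LDA (2.6 equiv), THF–DMPU, −20 to 45 °C; MeI, −78 to 0 °C; H3O+
Reagents that add atoms: iodomethane, CI
Why: Alkylation of the carboxylic acid dianion; MeI approaches C1 anti to the pseudo-axial sec-butyl group on C2, giving the quaternary centre with axial methyl.

Step 19
Reactants: 27 C1-methylated acid
Product: 30 methyl ketone diol (C5–OH and C6–OH free; C8 methylidene), via dilithium gem-diolate 28 (not isolated), via acetonide methyl ketone 29 (not isolated)
Conditions: MeLi (6 equiv), THF, 0 °C to rt; inverse quench into 1 M HCl; then MeOH, rt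
Reagents that add atoms: methyllithium, [Li]C
Why: Organolithium addition to a lithium carboxylate stops at the gem-diolate, which gives the methyl ketone only on quench, and the same acidic methanolic work-up hydrolyses the acetonide.

Step 20
Reactants: 30 methyl ketone diol
Product: 31 C8-methyl diol ketone (C8 methyl α)
Conditions: H2 (1 atm), [Ir(cod)(PCy3)(py)]PF6 (5 mol%), CH2Cl2, 0 °C
Reagents that add atoms: none
Why: Hydroxyl-directed hydrogenation; the iridium bound to the axial C6–OH delivers H2 to the β face of the exocyclic alkene (equatorial C8 methyl), while the hindered, undirected ring alkene is expected to survive.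

Step 21
Reactants: 31 C8-methyl diol ketone
Product: 33 triol (C5–OH; C6–OH; 3-hydroxypropanoyl chain), via tris-TMS enol ether 32 (not isolated)
Conditions: TMSOTf, Et3N, CH2Cl2, −78 to 0 °C; then 37% aq. HCHO, Yb(OTf)3 (20 mol%), THF, rt; 1 M HCl work-up
Reagents that add atoms: formaldehyde, C=O
Why: The ketone can enolise only towards its methyl group, and a Lewis-acid-catalysed Mukaiyama aldol reaction of the silyl enol ether with aqueous formaldehyde adds C11; the transient TMS ethers are lost on acidic work-up.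

Step 22
Reactants: 33 triol
Product: 34 C5,C11-bis-TBS ether (C6–OH free)
Conditions: TBSCl (2.2 equiv), imidazole, DMF, 0 °C
Reagents that add atoms: tert-butyldimethylsilyl chloride, CC(C)(C)[Si](C)(C)Cl
Why: Rate-controlled silylation; the primary C11–OH and the equatorial C5–OH react, while the axial C6–OH (1,3-diaxial to H-4a and H-8) is the slowest.

Step 23
Reactants: 34 bis-TBS ether; 18 3-methylglutaconic anhydride
Product: 36 Tandyukisin D, via bis-TBS half-ester 35 (not isolated)
Conditions: 18 (2 equiv), DMAP (0.2 equiv), pyridine–CH2Cl2, 0 °C to rt; then HF·pyridine, THF, 0 °C to rt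
Reagents that add atoms: none
Why: DMAP-catalysed alcoholysis of the cyclic anhydride at its non-conjugated carbonyl gives the Z half-ester with the conjugated acid free, and HF·pyridine then removes both TBS ethers under mildly acidic conditions that disfavour acyl migration and β-elimination.

**Compound list**

1 | (−)-quinic acid | C1[C@H]([C@H]([C@@H](C[C@@]1(C(=O)O)O)O)O)O | starting material
2 | 3,4-O-isopropylidene-1,5-quinide (acetonide γ-lactone) | C1[C@H]2OC(C)(C)O[C@H]2[C@H]3C[C@]1(O)C(=O)O3 | intermediate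
3 | acetonide triol, 1-(hydroxymethyl)cyclohexane-1,3-diol carrying the cis-4,5-acetonide | C1[C@H]2OC(C)(C)O[C@H]2[C@H](O)C[C@]1(O)CO | intermediate
4 | (3R,4S,5R)-3-hydroxy-4,5-(isopropylidenedioxy)cyclohexan-1-one | C1[C@H]2OC(C)(C)O[C@H]2[C@H](O)CC1=O | intermediate
5 | 3-O-mesylate of 4 | C1[C@H]2OC(C)(C)O[C@H]2[C@H](OS(C)(=O)=O)CC1=O | intermediate (not isolated)
6 | (4S,5R)-4,5-(isopropylidenedioxy)cyclohex-2-en-1-one | C1[C@H]2OC(C)(C)O[C@H]2C=CC1=O | intermediate
7 | 1-(trimethylsilyloxy)-3-vinyl-4,5-(isopropylidenedioxy)cyclohex-1-ene, vinyl trans to the adjacent acetonide oxygen | C=C[C@H]1[C@@H]2OC(C)(C)O[C@@H]2CC(O[Si](C)(C)C)=C1 | intermediate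
8 | tiglic acid, (E)-2-methylbut-2-enoic acid | C/C=C(\C)C(=O)O | starting material
9 | (R)-2-methylbutanoic acid | CC[C@@H](C)C(=O)O | intermediate
10 | (R)-2-methylbutan-1-ol | CC[C@@H](C)CO | intermediate
11 | (R)-2-methylbutanal | CC[C@@H](C)C=O | intermediate (not isolated)
12 | (3E,5R)-5-methylhept-3-en-2-one | CC[C@@H](C)/C=C/C(C)=O | intermediate
13 | (2R,3E,5R)-5-methylhept-3-en-2-ol | CC[C@@H](C)/C=C/[C@@H](C)O | intermediate
14 | (2R,3E,5R)-5-methylhept-3-en-2-yl bromoacetate | CC[C@@H](C)/C=C/[C@@H](C)OC(=O)CBr | intermediate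
15 | ethyl acetoacetate | CCOC(=O)CC(C)=O | starting material
16 | ethyl isodehydroacetate, ethyl 4,6-dimethyl-2-oxo-2H-pyran-5-carboxylate | CCOC(=O)C1=C(C)OC(=O)C=C1C | intermediate
17 | (Z)-3-methylglutaconic acid (used as E/Z mixture) | OC(=O)C/C(C)=C\C(=O)O | intermediate
18 | 3-methylglutaconic anhydride, 4-methyl-2H-pyran-2,6(3H)-dione | CC1=CC(=O)OC(=O)C1 | intermediate
19 | lithium enolate from 7 | C=C[C@H]1[C@@H]2OC(C)(C)O[C@@H]2CC(O[Li])=C1 | intermediate (not isolated)
20 | (2R,3E,5R)-5-methylhept-3-en-2-yl 2-[4,5-(isopropylidenedioxy)-2-oxo-6-vinylcyclohexyl]acetate, ring substituents trans, vinyl trans to adjacent O | C=C[C@H]1[C@@H]2OC(C)(C)O[C@@H]2CC(=O)[C@@H]1CC(=O)O[C@H](C)/C=C/[C@H](C)CC | intermediate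
21 | 2-methylidene analogue of 20 | C=C[C@H]1[C@@H]2OC(C)(C)O[C@@H]2CC(=C)[C@@H]1CC(=O)O[C@H](C)/C=C/[C@H](C)CC | intermediate
22 | trimethylsilyl ketene acetal of 21 (ring carbon cis to the allylic oxygen) | C=C[C@H]1[C@@H]2OC(C)(C)O[C@@H]2CC(=C)[C@@H]1/C=C(/O[Si](C)(C)C)O[C@H](C)/C=C/[C@H](C)CC | intermediate (not isolated)
23 | trimethylsilyl ester of 24 | C=C[C@H]1[C@@H]2OC(C)(C)O[C@@H]2CC(=C)[C@@H]1[C@H](C(=O)O[Si](C)(C)C)[C@H](/C=C/C)[C@H](C)CC | intermediate (not isolated)
24 | (3S,4E)-3-[(2R)-butan-2-yl]-2-[4,5-(isopropylidenedioxy)-2-methylidene-6-vinylcyclohexyl]hex-4-enoic acid (C1 epimers, major drawn) | C=C[C@H]1[C@@H]2OC(C)(C)O[C@@H]2CC(=C)[C@@H]1[C@H](C(=O)O)[C@H](/C=C/C)[C@H](C)CC | intermediate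
25 | trans-fused octalin acid: C1–CO2H (epimers, major drawn), C2 sec-butyl α, C3=C4, 5,6-acetonide β, C8 methylidene | CC[C@@H](C)[C@H]1C=C[C@H]2[C@@H]3OC(C)(C)O[C@@H]3CC(=C)[C@@H]2[C@@H]1C(=O)O | intermediate
26 | dilithium enediolate of 25 | CC[C@@H](C)[C@H]1C=C[C@H]2[C@@H]3OC(C)(C)O[C@@H]3CC(=C)[C@@H]2C1=C(O[Li])O[Li] | intermediate (not isolated)
27 | C1-methyl acid (C1 methyl β, CO2H α; otherwise as 25) | CC[C@@H](C)[C@H]1C=C[C@H]2[C@@H]3OC(C)(C)O[C@@H]3CC(=C)[C@@H]2[C@@]1(C)C(=O)O | intermediate
28 | dilithium gem-diolate from 27 and MeLi | CC[C@@H](C)[C@H]1C=C[C@H]2[C@@H]3OC(C)(C)O[C@@H]3CC(=C)[C@@H]2[C@@]1(C)C(C)(O[Li])O[Li] | intermediate (not isolated)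
29 | C1 methyl ketone with 5,6-acetonide and C8 methylidene | CC[C@@H](C)[C@H]1C=C[C@H]2[C@@H]3OC(C)(C)O[C@@H]3CC(=C)[C@@H]2[C@@]1(C)C(C)=O | intermediate (not isolated)
30 | C1 methyl ketone, 5β,6β-diol, C8 methylidene | CC[C@@H](C)[C@H]1C=C[C@H]2[C@H](O)[C@H](O)CC(=C)[C@@H]2[C@@]1(C)C(C)=O | intermediate
31 | C1 methyl ketone, 5β,6β-diol, C8 methyl α | CC[C@@H](C)[C@H]1C=C[C@H]2[C@H](O)[C@H](O)C[C@@H](C)[C@@H]2[C@@]1(C)C(C)=O | intermediate
32 | 5,6-bis-TMS ether, TMS enol ether of 31 | CC[C@@H](C)[C@H]1C=C[C@H]2[C@H](O[Si](C)(C)C)[C@H](O[Si](C)(C)C)C[C@@H](C)[C@@H]2[C@@]1(C)C(=C)O[Si](C)(C)C | intermediate (not isolated)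
33 | triol core (deacyl target): 5β,6β-diol with 3-hydroxypropanoyl chain | CC[C@@H](C)[C@H]1C=C[C@H]2[C@H](O)[C@H](O)C[C@@H](C)[C@@H]2[C@@]1(C)C(=O)CCO | intermediate
34 | C5,C11-bis-TBS ether of 33 (C6–OH free) | CC[C@@H](C)[C@H]1C=C[C@H]2[C@H](O[Si](C)(C)C(C)(C)C)[C@H](O)C[C@@H](C)[C@@H]2[C@@]1(C)C(=O)CCO[Si](C)(C)C(C)(C)C | intermediate
35 | C5,C11-bis-TBS ether of Tandyukisin D | CC[C@@H](C)[C@H]1C=C[C@H]2[C@H](O[Si](C)(C)C(C)(C)C)[C@H](OC(=O)C/C(C)=C\C(=O)O)C[C@@H](C)[C@@H]2[C@@]1(C)C(=O)CCO[Si](C)(C)C(C)(C)C | intermediate (not isolated)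
36 | Tandyukisin D (1S,2S,4aR,5S,6R,8R,8aS; sec-butyl R; Z half-ester) | CC[C@@H](C)[C@H]1C=C[C@H]2[C@H](O)[C@H](OC(=O)C/C(C)=C\C(=O)O)C[C@@H](C)[C@@H]2[C@@]1(C)C(=O)CCO | target

**Step count and convergence**

Total: 23 steps. Longest linear sequence: 15 steps (steps 1–5, then 14–23; the tiglic acid branch, steps 6–10 then 14–23, is equally long), which is 15/23 ≈ 0.65 of the total.

**Three steps most likely to fail**

Step 14 (enolate alkylation). The hindered lithium enolate may react sluggishly with the bromoacetate, and the product ketone carries a β-oxygen that can be lost by E1cB elimination. The fallback sets out from enone 6 and bromoacetate 14 and rejoins the route at keto ester 20. Iodination of 6 (I2, pyridine, CCl4) gives the α-iodoenone F1. Zinc insertion into 14 (Zn dust, THF) gives the Reformatsky reagent F2. Negishi-type cross-coupling of F1 with F2 (Pd(PPh3)4, THF, rt) gives the 2-(alkoxycarbonylmethyl)enone F3. Conjugate addition of vinylmagnesium bromide (CuBr·SMe2 cat., THF, −78 °C) anti to the acetonide, followed by protonation and equilibration to the trans ketone, gives 20. The C8a–CH2 bond is thus made by cross-coupling before the vinyl group is added, and no enolate alkylation is needed.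

Step 19 (methyl ketone from the acid). The carboxylate sits on a quaternary carbon flanked by two branched centres and may resist MeLi. The fallback sets out from acid 27 and rejoins at acetonide methyl ketone 29. LiAlH4 reduces 27 to the neopentyl alcohol F4. Dess–Martin periodinane gives the aldehyde F5. MeMgBr adds to this far more accessible carbonyl to give the carbinol F6 as an epimer mixture. A second Dess–Martin oxidation gives 29, which is hydrolysed to 30 with HCl in MeOH as in step 19.

Step 23 (anhydride opening by a hindered axial alcohol). The C6–OH next to the C5 silyl ether may react slowly, and the anhydride and its half-ester can isomerise (E/Z, alkene migration). The fallback sets out from anhydride 18 and alcohol 34 and rejoins at target 36. Allyl alcohol opens 18 to the allyl half-ester F7. Its free conjugated acid is esterified with 2-(trimethylsilyl)ethanol (EDC, DMAP) to the mixed diester F8. Pd(PPh3)4 with morpholine removes the allyl group to give the acid F9. Yamaguchi esterification of 34 with F9 (2,4,6-trichlorobenzoyl chloride, Et3N, then DMAP) gives the fully protected ester F10. TBAF buffered with AcOH removes the silylethyl ester and both TBS ethers to give 36.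

**Further compounds**

F1 | step 14 | (4S,5R)-2-iodo-4,5-(isopropylidenedioxy)cyclohex-2-en-1-one | C1[C@H]2OC(C)(C)O[C@H]2C=C(I)C1=O
F2 | step 14 | bromozinc Reformatsky reagent of 14 | CC[C@@H](C)/C=C/[C@@H](C)OC(=O)C[Zn]Br
F3 | step 14 | (2R,3E,5R)-5-methylhept-3-en-2-yl 2-[(3S,4R)-3,4-(isopropylidenedioxy)-6-oxocyclohex-1-en-1-yl]acetate | C1[C@H]2OC(C)(C)O[C@H]2C=C(CC(=O)O[C@H](C)/C=C/[C@H](C)CC)C1=O
F4 | step 19 | C1 hydroxymethyl analogue of 27 (primary alcohol) | CC[C@@H](C)[C@H]1C=C[C@H]2[C@@H]3OC(C)(C)O[C@@H]3CC(=C)[C@@H]2[C@@]1(C)CO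
F5 | step 19 | C1 carbaldehyde analogue of 27 | CC[C@@H](C)[C@H]1C=C[C@H]2[C@@H]3OC(C)(C)O[C@@H]3CC(=C)[C@@H]2[C@@]1(C)C=O
F6 | step 19 | C1 (1-hydroxyethyl) analogue of 27 (carbinol epimers) | CC[C@@H](C)[C@H]1C=C[C@H]2[C@@H]3OC(C)(C)O[C@@H]3CC(=C)[C@@H]2[C@@]1(C)C(C)O
F7 | step 23 | (Z)-5-(allyloxy)-3-methyl-5-oxopent-2-enoic acid | C=CCOC(=O)C/C(C)=C\C(=O)O
F8 | step 23 | 5-allyl 1-[2-(trimethylsilyl)ethyl] (Z)-3-methylpent-2-enedioate | C=CCOC(=O)C/C(C)=C\C(=O)OCC[Si](C)(C)C
F9 | step 23 | (Z)-3-methyl-5-oxo-5-[2-(trimethylsilyl)ethoxy]pent-3-enoic acid | OC(=O)C/C(C)=C\C(=O)OCC[Si](C)(C)C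
F10 | step 23 | C5,C11-bis-TBS ether of Tandyukisin D 2-(trimethylsilyl)ethyl ester | CC[C@@H](C)[C@H]1C=C[C@H]2[C@H](O[Si](C)(C)C(C)(C)C)[C@H](OC(=O)C/C(C)=C\C(=O)OCC[Si](C)(C)C)C[C@@H](C)[C@@H]2[C@@]1(C)C(=O)CCO[Si](C)(C)C(C)(C)C
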